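Remark on the chemistry: atom labels (O1, C2, C3, C4, C4a, C5 to C8, C8a, primed numbers for ring B) are those of the flavone and are used for the same atoms in open-chain precursors; diketones 11 and F2 are drawn as diketo tautomers although they should exist mainly as chelated enols; compounds 1, 2 and 4 are assumed to be purchasable.

## Analysis of the target

The target is a flavone (2-aryl-4H-chromen-4-one) made of the benzo ring A, the γ-pyrone ring C and the pendant aryl ring B. Ring A is fully substituted (OH at C5, OMe at C6, OH at C7, OMe at C8), ring C carries only C3–H and the C4 carbonyl, and ring B has OH at C3' and C5' around OMe at C4'. There is no stereocentre, so the whole problem is one of regiochemistry among seven oxygens. The four free phenols make the compound electron-rich and easily oxidised, above all in base, so they should be unmasked only at the end; the C5 hydroxyl, hydrogen-bonded to the C4 carbonyl, is set apart from every other oxygen. The three methyl ethers that must be kept (O6, O8, O4') are each flanked by two oxygen substituents, are twisted out of the ring plane, and are therefore more labile towards Lewis acids than an ordinary anisole ether. Only ring C has to be built; the difficulty lies in the alternating OH/OMe pattern of the hexasubstituted ring A, which must be set without regioisomers. The strategy rests on the local symmetry of ring A about the C4a···C7 axis: C5 and C8a, the two oxygen-bearing carbons flanking C4a, are equivalent before ring C exists (as are C6 and C8), so both can start as methoxy carbons of a symmetrical aryl ketone, and this pentaoxygenated ring, with its aroyl group twisted out of conjugation, is the most easily oxidised part of an open-chain 1,3-diketone. After one-electron oxidation the diketone enol oxygen can therefore displace one of the two equivalent methoxy groups (closing O1–C8a), and the other becomes the chelated 5-methoxy group that a Lewis acid removes selectively.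

## Retrosynthetic reasoning

**13 from 12 (three O–CH2Ph bonds and the O5–CH3 bond).** The four phenols of 13 are masked in two ways in flavone 12: the three without a carbonyl neighbour (O7, O3', O5') as benzyl ethers, the one peri to C4=O as a methyl ether. The ring closure below needs a methoxy group at C5, and that methyl ether is the only one in 12 that a Lewis acid can single out, through chelation with the carbonyl oxygen. Benzyl is used for the others because it can be removed without touching the three hindered methyl ethers of the target. The forward step has to free four oxygens and leave three methyl ethers alone.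

**12 from 11 (O1–C8a).** Ring C is opened at O1–C8a and not at the usual O1–C2 bond. Cutting O1–C2 would require a ring A with one ortho oxygen free and the other protected, that is, a differentiation of two positions that are identical until ring C exists. Cutting O1–C8a with a methoxy group on C8a leads to the open-chain diketone 11, whose ring A has a mirror plane through C4a and C7. Its two ortho methoxy carbons are the same, so attack at either gives the same product, and the survivor is the C5 methoxy group that the last step removes. The gain is a ring A that can be made from a symmetrical arene without any regiochemical decision. The forward reaction must make an enol oxygen displace a methoxy group from an electron-rich arene carbon. No two-electron substitution does this, so it is run through the arene radical cation, generated at an anode on the most easily oxidised ring.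

**11 from 10 and 3 (C2–C3).** The diketone is cut between the central CH2 and the carbonyl carbon on the ring B side, giving methyl ketone 10 as enolate partner and ester 3 as acyl partner. The other cut (C3–C4) would need an acyl derivative of the pentaoxygenated ring, whose carbonyl carbon lies between two ortho methoxy groups and is a poor electrophile. The chosen polarity turns that hindrance into an advantage: 10 cannot condense with itself, and 3 has no α-hydrogen. One C–C bond joins the two halves.

**10 from 8 (aryl–acetyl bond).** Benzyl ether 8 has a single ring hydrogen, placed between two methoxy groups, which is the best situation for deprotonation by an alkyllithium. The resulting aryllithium 9 is acylated by an acetyl donor that stops at the ketone. Electrophilic acylation of 8 is avoided because the Lewis acids it needs would endanger the benzyl ether and the position is flanked on both sides.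

**8 from 7 and 2; 7 from 4 (O7–benzyl bond, then C7–O bond).** Phenol 7 is benzylated with 2, and 7 itself comes from the symmetrical arene 4. Arene 4 has two equivalent ring hydrogens, each between two methoxy groups. The route uses them one after the other: the first (through aryllithium 5 and borate 6) brings in the oxygen that becomes O7, the second (previous paragraph) brings in the carbon that becomes C4. Because this oxygen enters as a free phenol it can carry a protecting group different from the four methyl ethers, which later distinguishes O7 from O6 and O8.

**3 from 1 and 2 (two O–benzyl bonds).** Ester 3 comes from diol 1 by twofold O-benzylation with two equivalents of 2. The 4-methoxy group and the ester carbon of 1 are already those of ring B and C2 of the target.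

## Alternatives that were turned down

Alternative 1: ring A grown by ring expansion of a four-membered ring.
- Disconnection: ring A is cut at C8–C8a and C4a–C5 and built last, from a four-carbon cyclobutenone unit attached to a preformed pyranone ring.
- Forward key step: heating the racemic cyclobutenone A2 (4-{6-[3,5-bis(benzyloxy)-4-methoxyphenyl]-4-oxo-4H-pyran-3-yl}-2-tert-butoxy-4-hydroxy-3-methoxycyclobut-2-en-1-one) opens the four-membered ring to a dienylketene. A 6π electrocyclisation joins the ketene carbon to pyranone C2 (C8–C8a), and tautomerisation gives the 5,8-dihydroxyflavone A1 (2-[3,5-bis(benzyloxy)-4-methoxyphenyl]-7-tert-butoxy-5,8-dihydroxy-6-methoxy-4H-chromen-4-one).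
- For: this benzannulation type is well established, and on precedent it is stronger than the chosen key step. Each oxygen of ring A is placed by construction and O5, O6, O7 and O8 all emerge differentiated. The chelated O5–H should allow selective methylation of O8.
- Against: A2 must be assembled from two further building blocks, each several steps from purchasable material, by a carbonyl addition that has to choose between two similar ring carbonyl groups. The metallated pyranone partner is a vinylogous ester prone to conjugate addition and ring opening. A1 is a para-hydroquinone that should oxidise readily to the 5,8-quinone. After the key step O8-methylation, tert-butyl cleavage and debenzylation still remain.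
- Comparison: the route would run to well over ten steps. The chosen strategy offers seven steps and no regiochemical question, at the price of an unprecedented ring closure.

Alternative 2: intramolecular ester Wittig olefination.
- Disconnection: C2=C3.
- Forward key step: on heating the ylide ester A4 (3,5-bis(benzyloxy)-4,6-dimethoxy-2-[2-(triphenylphosphoranylidene)acetyl]phenyl 3,5-bis(benzyloxy)-4-methoxybenzoate), the ylide carbon (future C3) attacks the aryl ester carbonyl (future C2). Loss of the phosphine oxide closes ring C and gives A3 (5,7-bis(benzyloxy)-2-[3,5-bis(benzyloxy)-4-methoxyphenyl]-6,8-dimethoxy-4H-chromen-4-one).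
- For: the conditions are neutral and the reaction type is known for chromones. All four phenols of A3 are benzyl ethers, so a single hydrogenolysis gives the target and no Lewis acid meets the hindered methyl ethers. On the end-game this alternative is stronger than the chosen route.
- Against: the ring A half of A4 carries three phenolic oxygens in three different states (one acylated, two benzylated) beside two methyl ethers. This is exactly the desymmetrisation of ring A that the chosen strategy avoids. α-Halogenation, phosphonium salt formation and ylide generation must then be carried out in the presence of an aryl ester that can transfer its acyl group.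
- Comparison: ten to twelve steps are to be expected. The chosen strategy gives up the clean hydrogenolytic end-game for a much shorter, symmetry-based approach to ring A.

Alternative 3: thermal aroylketene annulation onto the unprotected triol.
- Disconnection: C4–C4a and O1–C2, the two bonds between ring A and a three-carbon ring B fragment.
- Forward key step: heating the symmetric triol A6 (2,4-dimethoxybenzene-1,3,5-triol) with the β-keto ester A7 (ethyl 3-[3,5-bis(benzyloxy)-4-methoxyphenyl]-3-oxopropanoate) generates the aroylketene. It acylates the one free ring carbon of A6, and cyclodehydration gives A5 (2-[3,5-bis(benzyloxy)-4-methoxyphenyl]-5,7-dihydroxy-6,8-dimethoxy-4H-chromen-4-one).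
- For: this is the most convergent plan. Ring A needs no protecting group, A6 has one nucleophilic carbon, and only one hydrogenolysis follows. Counted from the fragments it is shorter than the chosen route.
- Against: A6 is not a purchasable compound. It is a very electron-rich, air-sensitive triol that must be made in several steps and then exposed unprotected to temperatures well above 200 °C. Under such conditions C-acylation (flavone) competes with O-acylation and closure in the Pechmann sense to the isomeric 2-pyrone. The benzyl ethers of A7 are also under thermal stress.
- Comparison: the chosen strategy keeps every phenol protected until the last step, uses stable intermediates from purchasable arenes, and its ring closure has only one possible regiochemical outcome.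

Key step: step 6

## Route

Step 1
Reactants: 1 methyl 3,5-dihydroxy-4-methoxybenzoate; 2 benzyl bromide
Product: 3 methyl 3,5-bis(benzyloxy)-4-methoxybenzoate
Conditions: BnBr (2.4 equiv), K2CO3, DMF, 60 °C
Reagents that add atoms: benzyl bromide, BrCc1ccccc1 (the second benzyl group; two equivalents of 2 are consumed, one for each phenol)
Why: Twofold Williamson ether synthesis (SN2 at the benzylic carbon by each of the two phenoxides, one molecule of 2 per oxygen); the methyl ester and the 4-methoxy group are inert to K2CO3 in DMF.

Step 2
Reactants: 4 1,2,4,5-tetramethoxybenzene
Product: 7 2,3,5,6-tetramethoxyphenol, via (2,3,5,6-tetramethoxyphenyl)lithium 5 (not isolated), via lithium trimethoxy(2,3,5,6-tetramethoxyphenyl)borate 6 (not isolated)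
Conditions: n-BuLi (1.05 equiv), THF, 0 °C to rt; B(OMe)3, −78 °C to rt; AcOH, 30% aq. H2O2, 0 °C
Reagents that add atoms: hydrogen peroxide, OO (oxygen of 7); only in the intermediates: n-butyllithium, [Li]CCCC (lithium of 5 and 6); trimethyl borate, COB(OC)OC (boron and methoxy groups of 6)
Why: Directed ortho-metalation (the two ring hydrogens of 4 are equivalent and each lies between two methoxy groups, so one equivalent of base should give a single aryllithium), borylation, and peroxide-induced 1,2-migration of the aryl group from boron to oxygen (standard arylboron-to-phenol oxidation); the weakly acidic medium at 0 °C should keep the electron-rich phenol from further oxidation.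

Step 3
Reactants: 7 2,3,5,6-tetramethoxyphenol; 2 benzyl bromide
Product: 8 3-(benzyloxy)-1,2,4,5-tetramethoxybenzene
Conditions: BnBr (1.2 equiv), K2CO3, DMF, 50 °C
Reagents that add atoms: none
Why: Williamson ether synthesis; the phenoxide of 7 is flanked by two methoxy groups but should still be alkylated cleanly on oxygen by a primary benzylic bromide in a dipolar aprotic solvent.

Step 4
Reactants: 8 3-(benzyloxy)-1,2,4,5-tetramethoxybenzene
Product: 10 1-[4-(benzyloxy)-2,3,5,6-tetramethoxyphenyl]ethan-1-one, via [4-(benzyloxy)-2,3,5,6-tetramethoxyphenyl]lithium 9 (not isolated)
Conditions: n-BuLi (1.1 equiv), THF, 0 °C; MeC(O)N(OMe)Me, −78 °C to 0 °C; aq. HCl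
Reagents that add atoms: N-methoxy-N-methylacetamide, CC(=O)N(C)OC (acetyl group); only in the intermediate: n-butyllithium, [Li]CCCC (lithium of 9)
Why: Directed ortho-metalation of the only ring C–H, again flanked by two methoxy groups, followed by Weinreb ketone synthesis, in which the chelated tetrahedral adduct survives until work-up and prevents over-addition; n-BuLi at 0 °C is expected to remove this doubly activated ring proton faster than a benzylic proton of the ether.

Step 5
Reactants: 10 1-[4-(benzyloxy)-2,3,5,6-tetramethoxyphenyl]ethan-1-one; 3 methyl 3,5-bis(benzyloxy)-4-methoxybenzoate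
Product: 11 1-[4-(benzyloxy)-2,3,5,6-tetramethoxyphenyl]-3-[3,5-bis(benzyloxy)-4-methoxyphenyl]propane-1,3-dione
Conditions: NaH (2.5 equiv), THF, reflux; aq. HCl
Reagents that add atoms: none
Why: Crossed Claisen condensation: only 10 can form an enolate and only 3 is an accessible acyl acceptor (the carbonyl of 10 is shielded by two ortho methoxy groups, which also suppresses self-condensation); deprotonation of the product 1,3-diketone by the second equivalent of base drives the equilibrium.

Step 6
Reactants: 11 1-[4-(benzyloxy)-2,3,5,6-tetramethoxyphenyl]-3-[3,5-bis(benzyloxy)-4-methoxyphenyl]propane-1,3-dione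
Product: 12 7-(benzyloxy)-2-[3,5-bis(benzyloxy)-4-methoxyphenyl]-5,6,8-trimethoxy-4H-chromen-4-one
Conditions: reticulated vitreous carbon anode, Pt cathode, divided cell, Bu4NPF6 (0.1 M), MeCN/HFIP (4:1), controlled potential at the first anodic wave of 11, substoichiometric charge (ca. 0.2 F/mol), rt, Ar
Reagents that add atoms: none
Why: Proposed new method: one-electron oxidation at the carbon anode should occur on the pentaalkoxy ring A of 11 (its aroyl group is twisted out of conjugation, so it is the lowest-potential π system), and in the radical cation the methoxy-bearing ortho carbon C8a is attacked ipso by the oxygen of the enolised C2 carbonyl to give a ring-fused, ketal-type cyclohexadienyl radical; loss of methanol, assisted by the hydrogen-bond-donating co-solvent, then gives the radical cation of 12, which should be a stronger oxidant than 11 because ring A is now conjugated with C4=O, so it takes an electron from the next molecule of 11 and the overall redox-neutral change needs only a catalytic charge. The closest known reaction type is cation-radical-accelerated nucleophilic aromatic substitution of methoxyarenes by heteroatom nucleophiles under photoredox catalysis; the step proposed here is an intramolecular, anode-initiated variant with an enol oxygen as the nucleophile. Ring C closes by attack on an arene carbon, 6-exo-trig when counted on the C8–C8a π bond (the fusion bond C4a–C8a lies inside the new ring). No stereocentre is formed. The step needs oxidation at ring A and not at ring B or the enol, and attack at an ortho methoxy carbon and not at another alkoxy carbon: the first should follow from the order of oxidation potentials, the second from ring size, since only the two ortho carbons can be reached by the enol oxygen through a six-membered transition state, and these two are equivalent by symmetry. The hydrogen-bonded enol has to rotate about C3–C4 to bring its oxygen over ring A, which the protic fluorinated co-solvent should make easier by competing for the internal hydrogen bond.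

Step 7
Reactants: 12 7-(benzyloxy)-2-[3,5-bis(benzyloxy)-4-methoxyphenyl]-5,6,8-trimethoxy-4H-chromen-4-one
Product: 13 5,7-dihydroxy-2-(3,5-dihydroxy-4-methoxyphenyl)-6,8-dimethoxy-4H-chromen-4-one (CNP0185233.0)
Conditions: BCl3 (6 equiv), C6HMe5 (10 equiv), CH2Cl2, −78 °C to 0 °C; MeOH; aq. HCl
Reagents that add atoms: none
Why: Lewis-acid ether cleavage: BCl3 is held between the C4 carbonyl oxygen and O5, and the chelated 5-methyl ether is cleaved by chloride (chelation-controlled demethylation peri to a carbonyl), while the three benzyl ethers ionise at low temperature and pentamethylbenzene traps the benzyl cations by Friedel–Crafts alkylation so that the electron-rich rings are not C-benzylated. The methyl ethers at O6, O8 and O4' have no carbonyl partner and should survive as long as the mixture is not warmed above 0 °C.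

## Compound list

1 | methyl 3,5-dihydroxy-4-methoxybenzoate | COC(=O)c1cc(O)c(OC)c(O)c1 | starting material
2 | benzyl bromide | BrCc1ccccc1 | starting material
3 | methyl 3,5-bis(benzyloxy)-4-methoxybenzoate | COC(=O)c1cc(OCc2ccccc2)c(OC)c(OCc2ccccc2)c1 | intermediate
4 | 1,2,4,5-tetramethoxybenzene | COc1cc(OC)c(OC)cc1OC | starting material
5 | (2,3,5,6-tetramethoxyphenyl)lithium | [Li]c1c(OC)c(OC)cc(OC)c1OC | intermediate
6 | lithium trimethoxy(2,3,5,6-tetramethoxyphenyl)borate | [Li+].CO[B-](OC)(OC)c1c(OC)c(OC)cc(OC)c1OC | intermediate
7 | 2,3,5,6-tetramethoxyphenol | COc1cc(OC)c(OC)c(O)c1OC | intermediate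
8 | 3-(benzyloxy)-1,2,4,5-tetramethoxybenzene | COc1cc(OC)c(OC)c(OCc2ccccc2)c1OC | intermediate
9 | [4-(benzyloxy)-2,3,5,6-tetramethoxyphenyl]lithium | [Li]c1c(OC)c(OC)c(OCc2ccccc2)c(OC)c1OC | intermediate
10 | 1-[4-(benzyloxy)-2,3,5,6-tetramethoxyphenyl]ethan-1-one | CC(=O)c1c(OC)c(OC)c(OCc2ccccc2)c(OC)c1OC | intermediate
11 | 1-[4-(benzyloxy)-2,3,5,6-tetramethoxyphenyl]-3-[3,5-bis(benzyloxy)-4-methoxyphenyl]propane-1,3-dione | COc1c(OC)c(OCc2ccccc2)c(OC)c(OC)c1C(=O)CC(=O)c1cc(OCc2ccccc2)c(OC)c(OCc2ccccc2)c1 | intermediate
12 | 7-(benzyloxy)-2-[3,5-bis(benzyloxy)-4-methoxyphenyl]-5,6,8-trimethoxy-4H-chromen-4-one | COc1c(OCc2ccccc2)cc(-c2cc(=O)c3c(OC)c(OC)c(OCc4ccccc4)c(OC)c3o2)cc1OCc1ccccc1 | intermediate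
13 | 5,7-dihydroxy-2-(3,5-dihydroxy-4-methoxyphenyl)-6,8-dimethoxy-4H-chromen-4-one | COc1c(O)cc(-c2cc(=O)c3c(O)c(OC)c(O)c(OC)c3o2)cc1O | target

## Step count and risk

Total step count: 7. Longest linear sequence: 6 steps (4 → 7 → 8 → 10 → 11 → 12 → 13; the ring B branch, step 1, joins at step 5).

**Step 6 (key step).**
- The radical cation of ring A may be consumed by other channels before the enol oxygen adds: cleavage of the O7 benzyl group (benzylic deprotonation or loss of a benzyl cation from the radical cation), or attack of adventitious water followed by oxidative demethylation towards a quinone.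
- The enol oxygen may fail to reach C8a, because the chelated enol holds it away from ring A and a neutral enol oxygen is a weak nucleophile.
- Electron transfer from 11 to the product radical cation may be too slow to carry a chain, so that a full equivalent of charge and longer exposure of 12 to the anode become necessary.
- Fallback (known chemistry; ring C is then closed at O1–C2): it sets out from 10 and 3 and comes back at 12. Chelation-controlled mono-demethylation of 10 with MgI2·OEt2 (toluene, 80 °C; the two ortho methoxy groups are equivalent) should give 1-[4-(benzyloxy)-2-hydroxy-3,5,6-trimethoxyphenyl]ethan-1-one F1. Its dianion (LiN(SiMe3)2, THF, −78 °C to rt) is condensed with ester 3 in a Claisen reaction to 1-[4-(benzyloxy)-2-hydroxy-3,5,6-trimethoxyphenyl]-3-[3,5-bis(benzyloxy)-4-methoxyphenyl]propane-1,3-dione F2. Acid-catalysed cyclodehydration (cat. H2SO4, AcOH, 80 °C) then gives 12.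

**Step 4.**
- Deprotonation at the benzylic CH2 of the ether may compete with ring metalation and lead to anionic rearrangement of the benzyl group.
- The hindered aryllithium may also act as a base towards the acetyl donor instead of adding to it.
- Fallback: it sets out from 8 and comes back at 9, and so at 10. Electrophilic bromination at the only free ring position (NBS, MeCN, 0 °C) should give 1-(benzyloxy)-4-bromo-2,3,5,6-tetramethoxybenzene F3. Bromine–lithium exchange (n-BuLi, THF, −78 °C) then gives 9 at a temperature at which benzylic deprotonation cannot compete, and acylation as in step 4 gives 10.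

**Step 5.**
- Acylation of the hindered enolate by an electron-rich ester may be slow, so that retro-Claisen cleavage by the liberated methoxide and incomplete conversion limit the yield.
- Fallback: it sets out from 3 and 10 and comes back at 11; aldol addition and oxidation replace the acylation. Reduction of 3 (LiAlH4, THF, 0 °C) gives [3,5-bis(benzyloxy)-4-methoxyphenyl]methanol F4, and oxidation (MnO2, CH2Cl2, rt) gives 3,5-bis(benzyloxy)-4-methoxybenzaldehyde F5. The lithium enolate of 10 (LiN(iPr)2, THF, −78 °C) adds to F5 to give racemic 1-[4-(benzyloxy)-2,3,5,6-tetramethoxyphenyl]-3-[3,5-bis(benzyloxy)-4-methoxyphenyl]-3-hydroxypropan-1-one F6. Dess–Martin oxidation (CH2Cl2, rt) then gives 11.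

**Step 7.**
- Over-reaction of the Lewis acid: the methyl ethers at O6, O8 and O4' are each flanked by two oxygens and may be cleaved after the chelated one, especially if the mixture warms.
- Incomplete trapping of benzyl cations would lead to C-benzylation of the phenolic rings.
- Fallback: it sets out from 12 and comes back at 13. Hydrogenolysis (H2, Pd/C, EtOAc/MeOH, rt) removes the three benzyl groups without any Lewis acid and should give 7-hydroxy-2-(3,5-dihydroxy-4-methoxyphenyl)-5,6,8-trimethoxy-4H-chromen-4-one F7. The chelated 5-methyl ether alone is then cleaved with AlCl3 in MeCN (rt), where the donor solvent attenuates the Lewis acid, to give 13.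

## Further compounds

F1 | step 6 | 1-[4-(benzyloxy)-2-hydroxy-3,5,6-trimethoxyphenyl]ethan-1-one | CC(=O)c1c(O)c(OC)c(OCc2ccccc2)c(OC)c1OC
F2 | step 6 | 1-[4-(benzyloxy)-2-hydroxy-3,5,6-trimethoxyphenyl]-3-[3,5-bis(benzyloxy)-4-methoxyphenyl]propane-1,3-dione | COc1c(OC)c(OCc2ccccc2)c(OC)c(O)c1C(=O)CC(=O)c1cc(OCc2ccccc2)c(OC)c(OCc2ccccc2)c1
F3 | step 4 | 1-(benzyloxy)-4-bromo-2,3,5,6-tetramethoxybenzene | COc1c(OC)c(OCc2ccccc2)c(OC)c(OC)c1Br
F4 | step 5 | [3,5-bis(benzyloxy)-4-methoxyphenyl]methanol | COc1c(OCc2ccccc2)cc(CO)cc1OCc1ccccc1
F5 | step 5 | 3,5-bis(benzyloxy)-4-methoxybenzaldehyde | COc1c(OCc2ccccc2)cc(C=O)cc1OCc1ccccc1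
F6 | step 5 | racemic 1-[4-(benzyloxy)-2,3,5,6-tetramethoxyphenyl]-3-[3,5-bis(benzyloxy)-4-methoxyphenyl]-3-hydroxypropan-1-one | COc1c(OC)c(OCc2ccccc2)c(OC)c(OC)c1C(=O)CC(O)c1cc(OCc2ccccc2)c(OC)c(OCc2ccccc2)c1
F7 | step 7 | 7-hydroxy-2-(3,5-dihydroxy-4-methoxyphenyl)-5,6,8-trimethoxy-4H-chromen-4-one | COc1c(O)cc(-c2cc(=O)c3c(OC)c(OC)c(O)c(OC)c3o2)cc1O
A1 | alternative 1 | 2-[3,5-bis(benzyloxy)-4-methoxyphenyl]-7-tert-butoxy-5,8-dihydroxy-6-methoxy-4H-chromen-4-one | COc1c(O)c2c(=O)cc(-c3cc(OCc4ccccc4)c(OC)c(OCc4ccccc4)c3)oc2c(O)c1OC(C)(C)C
A2 | alternative 1 | racemic 4-{6-[3,5-bis(benzyloxy)-4-methoxyphenyl]-4-oxo-4H-pyran-3-yl}-2-tert-butoxy-4-hydroxy-3-methoxycyclobut-2-en-1-one | COC1=C(OC(C)(C)C)C(=O)C1(O)c1coc(-c2cc(OCc3ccccc3)c(OC)c(OCc3ccccc3)c2)cc1=O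
A3 | alternative 2 | 5,7-bis(benzyloxy)-2-[3,5-bis(benzyloxy)-4-methoxyphenyl]-6,8-dimethoxy-4H-chromen-4-one | COc1c(OCc2ccccc2)cc(-c2cc(=O)c3c(OCc4ccccc4)c(OC)c(OCc4ccccc4)c(OC)c3o2)cc1OCc1ccccc1
A4 | alternative 2 | 3,5-bis(benzyloxy)-4,6-dimethoxy-2-[2-(triphenylphosphoranylidene)acetyl]phenyl 3,5-bis(benzyloxy)-4-methoxybenzoate | COc1c(OCc2ccccc2)cc(C(=O)Oc2c(OC)c(OCc3ccccc3)c(OC)c(OCc3ccccc3)c2C(=O)C=P(c2ccccc2)(c2ccccc2)c2ccccc2)cc1OCc1ccccc1
A5 | alternative 3 | 2-[3,5-bis(benzyloxy)-4-methoxyphenyl]-5,7-dihydroxy-6,8-dimethoxy-4H-chromen-4-one | COc1c(OCc2ccccc2)cc(-c2cc(=O)c3c(O)c(OC)c(O)c(OC)c3o2)cc1OCc1ccccc1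
A6 | alternative 3 | 2,4-dimethoxybenzene-1,3,5-triol | COc1c(O)cc(O)c(OC)c1O
A7 | alternative 3 | ethyl 3-[3,5-bis(benzyloxy)-4-methoxyphenyl]-3-oxopropanoate | CCOC(=O)CC(=O)c1cc(OCc2ccccc2)c(OC)c(OCc2ccccc2)c1
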